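## Analysis of the target

The target 19 is (4S)-5,8-dihydroxy-4-(4-hydroxy-8-methoxynaphthalen-1-yl)-3,4-dihydronaphthalen-1(2H)-one. It is a tetralone (ring C = cyclohexanone C1–C4, ring D = hydroquinone C4a–C8a) joined through its sp3 carbon C4 to C1′ of a naphthalene (ring A = C1′–C4′ with the free hydroxyl at C4′, ring B = C5′–C8′ with the methoxy group at C8′). C4 is the only stereocentre. It is doubly benzylic, flanked by the C5 hydroxyl on one side and the peri C8′ methoxy group on the other, and is S (priorities C4a > C1′ > C3 > H). It is not alpha to the ketone, so enolisation cannot scramble it. It is lost, however, if ring C ever becomes aromatic, or if ring D reaches a quinone that can tautomerise through C4–H. The sensitive groups are the hydroquinone of ring D and the para-alkylated naphthol of ring A, both easily oxidised under basic conditions, and the aryl ketone next to the C8 hydroxyl. The difficulty is to make a crowded diaryl methine as one enantiomer with no neighbouring group to direct it, and to tell four arene oxygens apart. The plan rests on one feature: ring D, with para oxygens at C5 and C8 and the fusion bond C4a–C8a, is the enol form of a 1,4-benzoquinone unit, and C1–C2–C3–C4 is a four-carbon chain oxygenated at one end and arylated at the other, so C4–C4a and C1–C8a are the two bonds of a Diels–Alder reaction.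

## Retrosynthetic reasoning

**19 ⇒ 18 ⇒ 17 (O–benzyl and O–acetyl bonds).** The three phenols are uncovered last. The naphthol oxygen is carried as a benzyl ether, which has to survive an organolithium, a ruthenium carbene, a silyl triflate, a Lewis acid, fluoride and a periodinane. The ring D oxygens are carried as acetates, because they can be put on in the same operation that aromatises ring D. The acetates go first and the benzyl group last, so that 19 is released under neutral, reducing conditions.

**17 ⇒ 16 ⇒ 15 (C1 oxidation level).** The ketone is taken back to a silyl-protected secondary alcohol. C1 must stay at the alcohol level while ring C is unsaturated: a C1 carbonyl next to a C2=C3 bond would be the keto tautomer of a naphthol and would erase C4. The forward steps are a desilylation that must not move the neighbouring C8 acetate, and an oxidation.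

**15 ⇒ 14 (C2=C3 unsaturation).** Putting a double bond back between C2 and C3 reveals the cyclohexene of a cycloadduct. The forward step must saturate a cis-alkene without cleaving the benzyl ether or the benzylic C1–O bond and without moving the double bond toward C4.

**14 ⇒ 13 ⇒ 12 (ring D as an enedione).** The aromatic ring D is the double enol of a cis-fused cyclohexenedione. No C–C bond is cut; the hydrogens return to C4a and C8a. Both ring D oxygens then come from a quinone, and no arene functionalisation is needed.

**12 ⇒ 10 + 11 (C4–C4a and C1–C8a; C8–C8a and C5–C4a in the numbering of 12).** These are the only two bonds whose cleavage gives a symmetric, commercial six-carbon dienophile and a diene that carries both ring C substituents at its ends. The cut runs next to the stereocentre, so the ring-forming step also creates C4. Forward, the cycloaddition must be endo and face-selective; the symmetry of 11 removes any question of orientation. The centres at C4a, C8a and C1 are erased later, so only the face matters in the end.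

**10 ⇒ 9 (O–Si bond, γ-hydrogen returned).** The silyl dienol ether comes from the conjugated E-enal by O-silylation and loss of the benzylic γ-proton. The s-trans enal delivers the 1E enol ether, and the new styrene bond forms E for steric reasons. A Wittig extension of a C1′ aldehyde with an unstabilised ylide carrying a masked aldehyde was set aside. Such ylides give mainly the Z styrene, and α-deprotonation of the resulting β,γ-unsaturated aldehyde favours the Z enol ether. Both are the wrong geometry for a diene that must reach the s-cis conformation.

**9 ⇒ 7 + 8 (C2=C3 of the butenal).** Cross-metathesis of the allylarene with a commercial enal supplies the last two carbons and sets the E-enal under thermodynamic control.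

**7 ⇒ 6 ⇒ 4 + 5 (C1′–CH2 bond).** The allyl group is attached to the aryl anion generated from the aryl bromide. The bromine marks the position peri to the methoxy group.

**4 ⇒ 3 ⇒ 2 ⇒ 1 (O–benzyl, C–Br, O–methyl).** The order matters. The symmetric diol 1 is methylated once. Bromination follows while the other hydroxyl is still free, so that the stronger donor directs the electrophile para within its own ring. Benzylation comes after that.

## Alternatives that were turned down

**Alternative 1: aryne–furan cycloaddition to build ring A.**
- Disconnection: C1′–C8a′ and C4′–C4a′.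
- Forward key step: the methoxy-substituted aryne released by fluoride from silyl triflate A3 adds across C2 and C5 of the furyl tetralone A2. This gives the oxygen-bridged cycloadduct A1, which acid then opens to the C4′ naphthol.
- For: it is convergent. The crowded C4–C1′ bond is made while the aryl partner is only a furan. The methoxy group is in the aryne from the start and the C4′ hydroxyl comes from the furan oxygen, so the naphthalene oxygens are differentiated by construction. On that point it is stronger than the chosen route, which depends on a regioselective bromination (step 2).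
- Against:
  - The aryne can add in two orientations. The one needed puts the bulky tetralone-bearing bridgehead next to the methoxy carbon, which should be the disfavoured one.
  - The basic fluoride medium meets an enolisable ketone that can itself add to the aryne.
  - Acid opening of A1 creates a cation at C1′ directly beside C4.
  - The step does not create C4, so A2 must already be a single enantiomer and needs an asymmetric ring-forming step of its own.
- Comparison: the chosen route offers instead a ring-forming step that also sets C4 from an achiral diene, with no orientational isomers.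

**Alternative 2: cobalt (2+2+2) cycloaddition.**
- Disconnection: C4a–C8a, C5–C6 and C7–C8.
- Forward key step: CpCo(CO)2 A7 co-cyclises the diyne bis(boronate) A5 with acetylene A6 to give the tetralin bis(boronate) A4. The C–B bonds are then oxidised to the hydroquinone.
- For: three C–C bonds and two rings form at once. Boron fixes the C5 and C8 oxygens. Ring C is never unsaturated, so there is no risk of aromatising it; on that point it is stronger than the chosen route, which passes through the 1,4-dihydronaphthalene 14.
- Against:
  - C4 must exist beforehand in the open chain of A5 as a propargylic, benzylic methine. That is harder to make as one enantiomer and easier to racemise than anything in the chosen route.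
  - A5 needs a long preparation.
  - A6 trimerises with itself and A5 can oligomerise.
  - One boronate ends up wedged between the ring fusion and the naphthyl-bearing C4, which strains the metallacycle.
  - Two hindered aryl boronates must be oxidised beside an electron-rich naphthalene.
- Comparison: the chosen route draws all ten tetralone carbons from 5, 8 and 11 and sets C4 catalytically in the ring-forming step.

**Alternative 3: Wolff rearrangement and 6π closure to build ring B last.**
- Disconnection: C8′–C8a′.
- Forward key step: irradiation of diazoketone A9 gives, by Wolff rearrangement, a ketene that closes onto the arene to form naphthol A8. The new hydroxyl is then methylated.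
- For: the C8′ oxygen appears at a defined position and is chemically distinct from the benzylated C4′ oxygen. This is at least as strong as the chosen route on oxygen differentiation and needs no electrophilic substitution.
- Against:
  - The closure must occur at the arene carbon lying between the side chain and the bulky tetralin substituent, building the peri strain in the ring-forming transition state.
  - It passes through a dearomatised intermediate.
  - The alkene must be Z for closure.
  - The tetralone must be masked as a ketal, because an ortho-alkyl aryl ketone would photoenolise through C4–H.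
  - The whole sequence is linear, late-stage work on a chiral tetralin whose C4 was set by some other reaction.
- Comparison: the chosen route reaches the naphthalene fragment in three steps from a commodity diol and sets C4 in the key step.

Key step: step 7

Remark on numbering: compounds 13–19 carry the tetralone numbering of the target (C1 oxygenated carbon, C4 stereocentre, C5 and C8 oxygenated arene carbons); adduct 12 is numbered as a naphthalene-1,4-dione.

Assumption: the sense of induction of the BINOL–titanium catalyst with this diene cannot be predicted with confidence. The route is written for the BINOL enantiomer that gives 12; the first run shows which one that is.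

## Route

Step 1
Reactants: 1 naphthalene-1,5-diol
Product: 2 5-methoxynaphthalen-1-ol
Conditions: MeI (1.0 equiv), K2CO3 (1.0 equiv), acetone, reflux
Reagents that add atoms: iodomethane, CI
Why: Williamson O-methylation of the symmetric diol with one equivalent of base and electrophile should give mainly the mono-ether; the neutral dimethyl ether and the more polar diol are removed by base extraction and chromatography.

Step 2
Reactants: 2 5-methoxynaphthalen-1-ol
Product: 3 4-bromo-5-methoxynaphthalen-1-ol
Conditions: NBS (1.0 equiv), MeCN, −20 → 0 °C, dark
Reagents that add atoms: N-bromosuccinimide, O=C1CCC(=O)N1Br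
Why: Electrophilic aromatic bromination; the free hydroxyl activates its own ring more than the methoxy group activates the other, and in a polar solvent attack para to the hydroxyl (C4) should be preferred over ortho (C2).

Step 3
Reactants: 3 4-bromo-5-methoxynaphthalen-1-ol
Product: 4 1-(benzyloxy)-4-bromo-5-methoxynaphthalene
Conditions: BnBr (1.2 equiv), K2CO3 (1.5 equiv), DMF, rt
Reagents that add atoms: benzyl bromide, BrCc1ccccc1
Why: Williamson ether synthesis on the naphthol; the benzyl ether tolerates every later reagent and is removed by hydrogenolysis in the last step.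

Step 4
Reactants: 4 1-(benzyloxy)-4-bromo-5-methoxynaphthalene; 5 3-bromoprop-1-ene (allyl bromide)
Product: 7 4-(benzyloxy)-8-methoxy-1-(prop-2-en-1-yl)naphthalene, via aryllithium 6 (not isolated)
Conditions: n-BuLi (1.05 equiv), THF, −78 °C; CuBr·SMe2 (10 mol %), then 5 (1.5 equiv), −78 → 0 °C
Reagents that add atoms: none
Why: Bromine–lithium exchange at −78 °C is faster than any attack on the benzyl ether, and the aryllithium, held by the peri methoxy group, undergoes copper-catalysed allylic substitution with allyl bromide.

Step 5
Reactants: 7 4-(benzyloxy)-8-methoxy-1-(prop-2-en-1-yl)naphthalene; 8 (2E)-but-2-enal (crotonaldehyde)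
Product: 9 (2E)-4-[4-(benzyloxy)-8-methoxynaphthalen-1-yl]but-2-enal
Conditions: 8 (5 equiv), RuCl2(SIMes)(=CH–C6H4-2-Oi-Pr) (second-generation Hoveyda–Grubbs catalyst, 5 mol %), CH2Cl2, 40 °C
Reagents that add atoms: none
Why: Olefin cross-metathesis of a terminal allylarene with an excess of an electron-poor enal; the excess suppresses homodimerisation and the conjugated product should form as the E isomer under thermodynamic control.

Step 6
Reactants: 9 (2E)-4-[4-(benzyloxy)-8-methoxynaphthalen-1-yl]but-2-enal
Product: 10 {[(1E,3E)-4-[4-(benzyloxy)-8-methoxynaphthalen-1-yl]buta-1,3-dien-1-yl]oxy}tri(propan-2-yl)silane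
Conditions: TIPSOTf (1.2 equiv), Et3N (2.0 equiv), Et2O, 0 °C → rt; filtration through Et3N-deactivated silica
Reagents that add atoms: triisopropylsilyl trifluoromethanesulfonate, CC(C)[Si](C(C)C)(C(C)C)OS(=O)(=O)C(F)(F)F
Why: Soft enolisation: O-silylation of the s-trans enal gives an oxocarbenium ion that loses the acidic benzylic γ-proton, so the enol ether bond should form 1E and the new styrene bond 3E, with the twisted naphthyl group turned away from C2. Any Z isomer cannot reach the s-cis conformation easily and should stay behind in step 7.

Step 7
Reactants: 10 {[(1E,3E)-4-[4-(benzyloxy)-8-methoxynaphthalen-1-yl]buta-1,3-dien-1-yl]oxy}tri(propan-2-yl)silane; 11 cyclohexa-2,5-diene-1,4-dione (1,4-benzoquinone)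
Product: 12 (4aR,5S,8R,8aR)-8-[4-(benzyloxy)-8-methoxynaphthalen-1-yl]-5-{[tri(propan-2-yl)silyl]oxy}-4a,5,8,8a-tetrahydronaphthalene-1,4-dione (endo adduct, cis ring fusion, the hydrogens at C4a, C5, C8 and C8a all on one face)
Conditions: TiCl2(Oi-Pr)2 (10 mol %), 1,1′-bi-2-naphthol (10 mol %, enantiomer chosen for the drawn configuration of 12), 4 Å MS (filtered off before use), 11 (2.0 equiv), CH2Cl2/toluene, −40 → −20 °C; rapid chromatography to remove surplus 11
Reagents that add atoms: none
Why: The titanium centre of the BINOL complex binds one carbonyl oxygen of 11, lowers the LUMO of the neighbouring C=C bond and shields one of its faces with a naphthyl ring of the ligand. Diene 10 then adds in a concerted, asynchronous, normal-electron-demand (4+2) cycloaddition in which the bond from its aryl-bearing terminus (remote from oxygen, largest HOMO coefficient) is the more advanced; the closest known reaction type is the BINOL–titanium-catalysed Diels–Alder reaction of quinones with 1-acyloxy- and 1-alkoxybutadienes. Ring C is closed by this one intermolecular cycloaddition, suprafacial on both partners, which forms C8–C8a and C5–C4a of 12 (C4–C4a and C1–C8a of the target). C8, the future C4, is set by the catalyst-controlled choice of quinone face together with the endo orientation; C5 is locked cis to it by the 1E,3E geometry of 10; C4a and C8a are cis to each other because the quinone alkene is Z, and their hydrogens share a face with those at C5 and C8 because the second quinone carbonyl lies under C2–C3 of the diene in the endo transition state. The step needs endo, facial and mono-addition selectivity: secondary orbital overlap and the Lewis acid should secure endo, the ligand the face, and the symmetry of 11 removes any question of orientation, while the excess of 11 and the lower dienophilicity of enedione 12 should prevent a second addition. The catalyst is freed from molecular sieves and the mixture kept cold so that 12 does not enolise in the flask, where surplus 11 would oxidise the resulting hydroquinone.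

Step 8
Reactants: 12 (4aR,5S,8R,8aR)-8-[4-(benzyloxy)-8-methoxynaphthalen-1-yl]-5-{[tri(propan-2-yl)silyl]oxy}-4a,5,8,8a-tetrahydronaphthalene-1,4-dione
Product: 14 (1S,4S)-4-[4-(benzyloxy)-8-methoxynaphthalen-1-yl]-1-{[tri(propan-2-yl)silyl]oxy}-1,4-dihydronaphthalene-5,8-diyl diacetate, via hydroquinone 13 (not isolated)
Conditions: Ac2O (4 equiv, present before the base), Et3N (4 equiv), DMAP (10 mol %), CH2Cl2, −20 → 0 °C
Reagents that add atoms: acetic anhydride, CC(=O)OC(C)=O
Why: Amine-promoted double enolisation of the cis-enedione gives the aromatic hydroquinone, which DMAP-catalysed acetylation traps as it forms, so no free phenol remains to expel the ortho-benzylic silyloxy group. C4a and C8a become sp2, and the centres at C1 and C4 are untouched (cis, 1S,4S).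

Step 9
Reactants: 14 (1S,4S)-4-[4-(benzyloxy)-8-methoxynaphthalen-1-yl]-1-{[tri(propan-2-yl)silyl]oxy}-1,4-dihydronaphthalene-5,8-diyl diacetate
Product: 15 (1S,4S)-4-[4-(benzyloxy)-8-methoxynaphthalen-1-yl]-1-{[tri(propan-2-yl)silyl]oxy}-1,2,3,4-tetrahydronaphthalene-5,8-diyl diacetate
Conditions: 2-nitrobenzenesulfonyl hydrazide (6 equiv, in portions), Et3N, CH2Cl2, rt
Reagents that add atoms: none
Why: Diimide, released from the sulfonyl hydrazide, transfers two hydrogens in a concerted syn fashion to the cis-disubstituted C2=C3 bond from the face opposite the aryl and silyloxy groups. It neither moves the double bond toward C4 nor cleaves benzylic C–O bonds, and no stereocentre is created.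

Step 10
Reactants: 15 (1S,4S)-4-[4-(benzyloxy)-8-methoxynaphthalen-1-yl]-1-{[tri(propan-2-yl)silyl]oxy}-1,2,3,4-tetrahydronaphthalene-5,8-diyl diacetate
Product: 16 (1S,4S)-4-[4-(benzyloxy)-8-methoxynaphthalen-1-yl]-1-hydroxy-1,2,3,4-tetrahydronaphthalene-5,8-diyl diacetate
Conditions: HF·pyridine, pyridine, THF, 0 °C → rt
Reagents that add atoms: none
Why: Fluoride cleaves the Si–O bond under acidic buffering, so no alkoxide forms that could take over the neighbouring C8 acetate; the aryl acetates and the benzyl ether are inert to these conditions.

Step 11
Reactants: 16 (1S,4S)-4-[4-(benzyloxy)-8-methoxynaphthalen-1-yl]-1-hydroxy-1,2,3,4-tetrahydronaphthalene-5,8-diyl diacetate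
Product: 17 (4S)-4-[4-(benzyloxy)-8-methoxynaphthalen-1-yl]-1-oxo-1,2,3,4-tetrahydronaphthalene-5,8-diyl diacetate
Conditions: Dess–Martin periodinane (1.5 equiv), CH2Cl2, 0 °C → rt
Reagents that add atoms: none
Why: Dess–Martin oxidation of the secondary benzylic alcohol to the aryl ketone; C4 is now the only stereocentre and, not being alpha to the carbonyl, is not epimerised.

Step 12
Reactants: 17 (4S)-4-[4-(benzyloxy)-8-methoxynaphthalen-1-yl]-1-oxo-1,2,3,4-tetrahydronaphthalene-5,8-diyl diacetate
Product: 18 (4S)-4-[4-(benzyloxy)-8-methoxynaphthalen-1-yl]-5,8-dihydroxy-3,4-dihydronaphthalen-1(2H)-one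
Conditions: K2CO3 (0.5 equiv), degassed MeOH, 0 °C, Ar; then aq. NH4Cl
Reagents that add atoms: none
Why: Base-catalysed methanolysis of the two aryl acetates, run cold and oxygen-free so that the acyl hydroquinone is not oxidised to a quinone that could tautomerise through C4–H; the benzyl ether is unaffected.

Step 13
Reactants: 18 (4S)-4-[4-(benzyloxy)-8-methoxynaphthalen-1-yl]-5,8-dihydroxy-3,4-dihydronaphthalen-1(2H)-one
Product: 19 (4S)-5,8-dihydroxy-4-(4-hydroxy-8-methoxynaphthalen-1-yl)-3,4-dihydronaphthalen-1(2H)-one
Conditions: H2 (1 atm), Pd/C (10 wt %), EtOAc, rt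
Reagents that add atoms: none
Why: Hydrogenolysis of the benzyl aryl ether over palladium; the ketone, hydrogen-bonded to the C8 hydroxyl, and the diaryl methine should not be reduced at 1 atm, and the neutral reducing medium protects the hydroquinone.

## Compound list

1 | naphthalene-1,5-diol | Oc1cccc2c(O)cccc12 | starting material
2 | 5-methoxynaphthalen-1-ol | COc1cccc2c(O)cccc12 | intermediate
3 | 4-bromo-5-methoxynaphthalen-1-ol | COc1cccc2c(O)ccc(Br)c12 | intermediate
4 | 1-(benzyloxy)-4-bromo-5-methoxynaphthalene | COc1cccc2c(OCc3ccccc3)ccc(Br)c12 | intermediate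
5 | 3-bromoprop-1-ene | C=CCBr | starting material
6 | [4-(benzyloxy)-8-methoxynaphthalen-1-yl]lithium | COc1cccc2c(OCc3ccccc3)ccc([Li])c12 | intermediate (not isolated)
7 | 4-(benzyloxy)-8-methoxy-1-(prop-2-en-1-yl)naphthalene | COc1cccc2c(OCc3ccccc3)ccc(CC=C)c12 | intermediate
8 | (2E)-but-2-enal | C/C=C/C=O | starting material
9 | (2E)-4-[4-(benzyloxy)-8-methoxynaphthalen-1-yl]but-2-enal | COc1cccc2c(OCc3ccccc3)ccc(C/C=C/C=O)c12 | intermediate
10 | {[(1E,3E)-4-[4-(benzyloxy)-8-methoxynaphthalen-1-yl]buta-1,3-dien-1-yl]oxy}tri(propan-2-yl)silane | COc1cccc2c(OCc3ccccc3)ccc(/C=C/C=C/O[Si](C(C)C)(C(C)C)C(C)C)c12 | intermediate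
11 | cyclohexa-2,5-diene-1,4-dione | O=C1C=CC(=O)C=C1 | starting material
12 | (4aR,5S,8R,8aR)-8-[4-(benzyloxy)-8-methoxynaphthalen-1-yl]-5-{[tri(propan-2-yl)silyl]oxy}-4a,5,8,8a-tetrahydronaphthalene-1,4-dione | COc1cccc2c(OCc3ccccc3)ccc(c12)[C@@H]1C=C[C@H](O[Si](C(C)C)(C(C)C)C(C)C)[C@@H]2C(=O)C=CC(=O)[C@H]12 | intermediate
13 | (1S,4S)-4-[4-(benzyloxy)-8-methoxynaphthalen-1-yl]-1-{[tri(propan-2-yl)silyl]oxy}-1,4-dihydronaphthalene-5,8-diol | COc1cccc2c(OCc3ccccc3)ccc(c12)[C@@H]1C=C[C@H](O[Si](C(C)C)(C(C)C)C(C)C)c2c(O)ccc(O)c12 | intermediate (not isolated)
14 | (1S,4S)-4-[4-(benzyloxy)-8-methoxynaphthalen-1-yl]-1-{[tri(propan-2-yl)silyl]oxy}-1,4-dihydronaphthalene-5,8-diyl diacetate | COc1cccc2c(OCc3ccccc3)ccc(c12)[C@@H]1C=C[C@H](O[Si](C(C)C)(C(C)C)C(C)C)c2c(OC(C)=O)ccc(OC(C)=O)c12 | intermediate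
15 | (1S,4S)-4-[4-(benzyloxy)-8-methoxynaphthalen-1-yl]-1-{[tri(propan-2-yl)silyl]oxy}-1,2,3,4-tetrahydronaphthalene-5,8-diyl diacetate | COc1cccc2c(OCc3ccccc3)ccc(c12)[C@@H]1CC[C@H](O[Si](C(C)C)(C(C)C)C(C)C)c2c(OC(C)=O)ccc(OC(C)=O)c12 | intermediate
16 | (1S,4S)-4-[4-(benzyloxy)-8-methoxynaphthalen-1-yl]-1-hydroxy-1,2,3,4-tetrahydronaphthalene-5,8-diyl diacetate | COc1cccc2c(OCc3ccccc3)ccc(c12)[C@@H]1CC[C@H](O)c2c(OC(C)=O)ccc(OC(C)=O)c12 | intermediate
17 | (4S)-4-[4-(benzyloxy)-8-methoxynaphthalen-1-yl]-1-oxo-1,2,3,4-tetrahydronaphthalene-5,8-diyl diacetate | COc1cccc2c(OCc3ccccc3)ccc(c12)[C@@H]1CCC(=O)c2c(OC(C)=O)ccc(OC(C)=O)c12 | intermediate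
18 | (4S)-4-[4-(benzyloxy)-8-methoxynaphthalen-1-yl]-5,8-dihydroxy-3,4-dihydronaphthalen-1(2H)-one | COc1cccc2c(OCc3ccccc3)ccc(c12)[C@@H]1CCC(=O)c2c(O)ccc(O)c12 | intermediate
19 | (4S)-5,8-dihydroxy-4-(4-hydroxy-8-methoxynaphthalen-1-yl)-3,4-dihydronaphthalen-1(2H)-one | COc1cccc2c(O)ccc([C@@H]3CCC(=O)c4c(O)ccc(O)c43)c12 | target

## Step count and least certain steps

Total step count: 13. Longest linear sequence: 13 steps (1 → 19); compounds 5, 8 and 11 are bought.

**Step 7 (key step).** The most likely failure is poor facial discrimination: 11 binds the titanium centre through a single carbonyl, without a second anchoring point, so the ligand may differentiate the two faces only weakly. A slow cycloaddition at the crowded aryl-bearing diene terminus would also give the Lewis acid time to desilylate 10, and would let 12 enolise and be oxidised by surplus 11. Changing to another chiral Lewis acid would be a change of conditions only. The fallback abandons asymmetric induction. It sets out from 10 and 11, which are combined without any ligand or metal in toluene at rt to 60 °C to give the racemic endo adduct F1. This is acetylated as in step 8 to the racemic diacetate F2. The enantiomers of F2 are separated by preparative chromatography on a polysaccharide-based chiral stationary phase. The route is rejoined at 14.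

**Step 8.** The risk is loss of silanol by β-elimination from the mono-enolate before the second enolisation. That would lead on to aromatisation of ring C and destroy C4. The fallback avoids a free enolate. It sets out from 12, which is treated with TBSOTf and Et3N in CH2Cl2 at −78 °C (carbonyl silylation, then deprotonation) to give the bis(tert-butyldimethylsilyl) ether F3. CsF and Ac2O in MeCN then exchange the two aryl silyl ethers for acetates while the alkyl triisopropylsilyl ether stays. The route is rejoined at 14.

**Step 2.** The risk is attack of the electrophile at C2 (ortho to the hydroxyl) or at C8 (para to the methoxy group in the other ring), and double bromination, because both rings are activated. The fallback fixes the position by oxidation instead of substitution and sets out from 2.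
- PhI(OAc)2 in aqueous MeCN gives 5-methoxynaphthalene-1,4-dione F4; para-quinone formation leaves no regiochemical choice.
- Na2S2O4 reduces it to 5-methoxynaphthalene-1,4-diol F5.
- One equivalent of BnBr with K2CO3 in acetone should benzylate the hydroxyl remote from the methoxy group, since the other is held in a hydrogen bond to the peri methoxy oxygen and is more hindered. This gives 4-(benzyloxy)-8-methoxynaphthalen-1-ol F6.
- Tf2O and pyridine give 4-(benzyloxy)-8-methoxynaphthalen-1-yl trifluoromethanesulfonate F7.
- Stille coupling with allyltributylstannane (Pd(PPh3)4, LiCl, DMF, 90 °C) rejoins the route at 7.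

**Step 5.** The risk is migration of the allyl double bond into conjugation with the naphthalene by ruthenium hydride species, followed by metathesis of the isomerised alkene to a chain-shortened aldehyde, besides homodimerisation of 7. A few mol % of quinone 11 as a hydride scavenger is the first remedy. The fallback builds the enal by olefination and sets out from 4.
- Lithiation as in step 4 gives 6, which opens oxirane (BF3·OEt2, THF, −78 °C) to give 2-[4-(benzyloxy)-8-methoxynaphthalen-1-yl]ethan-1-ol F8.
- Dess–Martin oxidation gives [4-(benzyloxy)-8-methoxynaphthalen-1-yl]acetaldehyde F9.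
- Wittig reaction with the stabilised ylide (triphenylphosphoranylidene)acetaldehyde in toluene gives the E-enal and rejoins the route at 9.

## Further compounds

F1 | step 7 | racemic 12 (equimolar mixture of 12 and its enantiomer) | COc1cccc2c(OCc3ccccc3)ccc(c12)[C@@H]1C=C[C@H](O[Si](C(C)C)(C(C)C)C(C)C)[C@@H]2C(=O)C=CC(=O)[C@H]12.COc1cccc2c(OCc3ccccc3)ccc(c12)[C@H]1C=C[C@@H](O[Si](C(C)C)(C(C)C)C(C)C)[C@H]2C(=O)C=CC(=O)[C@@H]12
F2 | step 7 | racemic 14 (equimolar mixture of 14 and its enantiomer) | COc1cccc2c(OCc3ccccc3)ccc(c12)[C@@H]1C=C[C@H](O[Si](C(C)C)(C(C)C)C(C)C)c2c(OC(C)=O)ccc(OC(C)=O)c12.COc1cccc2c(OCc3ccccc3)ccc(c12)[C@H]1C=C[C@@H](O[Si](C(C)C)(C(C)C)C(C)C)c2c(OC(C)=O)ccc(OC(C)=O)c12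
F3 | step 8 | {[(1S,4S)-4-[4-(benzyloxy)-8-methoxynaphthalen-1-yl]-1-{[tri(propan-2-yl)silyl]oxy}-1,4-dihydronaphthalene-5,8-diyl]bis(oxy)}bis[tert-butyl(dimethyl)silane] | COc1cccc2c(OCc3ccccc3)ccc(c12)[C@@H]1C=C[C@H](O[Si](C(C)C)(C(C)C)C(C)C)c2c(O[Si](C)(C)C(C)(C)C)ccc(O[Si](C)(C)C(C)(C)C)c12
F4 | step 2 | 5-methoxynaphthalene-1,4-dione | COc1cccc2C(=O)C=CC(=O)c12
F5 | step 2 | 5-methoxynaphthalene-1,4-diol | COc1cccc2c(O)ccc(O)c12
F6 | step 2 | 4-(benzyloxy)-8-methoxynaphthalen-1-ol | COc1cccc2c(OCc3ccccc3)ccc(O)c12
F7 | step 2 | 4-(benzyloxy)-8-methoxynaphthalen-1-yl trifluoromethanesulfonate | COc1cccc2c(OCc3ccccc3)ccc(OS(=O)(=O)C(F)(F)F)c12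
F8 | step 5 | 2-[4-(benzyloxy)-8-methoxynaphthalen-1-yl]ethan-1-ol | COc1cccc2c(OCc3ccccc3)ccc(CCO)c12
F9 | step 5 | [4-(benzyloxy)-8-methoxynaphthalen-1-yl]acetaldehyde | COc1cccc2c(OCc3ccccc3)ccc(CC=O)c12
A1 | alternative 1 | 4-(8-methoxy-1,4-dihydro-1,4-epoxynaphthalen-1-yl)-1-oxo-1,2,3,4-tetrahydronaphthalene-5,8-diyl bis(2,2-dimethylpropanoate), C4 arranged as in 19, bridgeheads as a mixture | COc1cccc2C3OC(C=C3)(c12)[C@@H]1CCC(=O)c2c(OC(=O)C(C)(C)C)ccc(OC(=O)C(C)(C)C)c12
A2 | alternative 1 | 4-(furan-2-yl)-1-oxo-1,2,3,4-tetrahydronaphthalene-5,8-diyl bis(2,2-dimethylpropanoate), C4 arranged as in 19 | o1cccc1[C@@H]1CCC(=O)c2c(OC(=O)C(C)(C)C)ccc(OC(=O)C(C)(C)C)c12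
A3 | alternative 1 | 3-methoxy-2-(trimethylsilyl)phenyl trifluoromethanesulfonate | COc1cccc(OS(=O)(=O)C(F)(F)F)c1[Si](C)(C)C
A4 | alternative 2 | tert-butyl({4-[4-(benzyloxy)-8-methoxynaphthalen-1-yl]-5,8-bis(4,4,5,5-tetramethyl-1,3,2-dioxaborolan-2-yl)-1,2,3,4-tetrahydronaphthalen-1-yl}oxy)dimethylsilane, C4 arranged as in 19 | COc1cccc2c(OCc3ccccc3)ccc(c12)[C@@H]1CCC(O[Si](C)(C)C(C)(C)C)c2c(B3OC(C)(C)C(C)(C)O3)ccc(B3OC(C)(C)C(C)(C)O3)c12
A5 | alternative 2 | tert-butyl({6-[4-(benzyloxy)-8-methoxynaphthalen-1-yl]-1,8-bis(4,4,5,5-tetramethyl-1,3,2-dioxaborolan-2-yl)octa-1,7-diyn-3-yl}oxy)dimethylsilane | COc1cccc2c(OCc3ccccc3)ccc(c12)[C@@H](C#CB1OC(C)(C)C(C)(C)O1)CCC(O[Si](C)(C)C(C)(C)C)C#CB1OC(C)(C)C(C)(C)O1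
A6 | alternative 2 | ethyne (acetylene) | C#C
A7 | alternative 2 | dicarbonyl(cyclopentadienyl)cobalt, CpCo(CO)2 | [Co+].c1cc[cH-]c1.[C-]#[O+].[C-]#[O+]
A8 | alternative 3 | 4-[4-(benzyloxy)-8-hydroxynaphthalen-1-yl]-3,4-dihydro-2H-spiro[naphthalene-1,2′-[1,3]dioxolane]-5,8-diyl bis(2,2-dimethylpropanoate), C4 arranged as in 19 | Oc1cccc2c(OCc3ccccc3)ccc(c12)[C@@H]1CCC2(OCCO2)c2c(OC(=O)C(C)(C)C)ccc(OC(=O)C(C)(C)C)c12
A9 | alternative 3 | 4-{4-(benzyloxy)-3-[(1E)-4-diazo-3-oxobut-1-en-1-yl]phenyl}-3,4-dihydro-2H-spiro[naphthalene-1,2′-[1,3]dioxolane]-5,8-diyl bis(2,2-dimethylpropanoate), C4 arranged as in 19 | [N-]=[N+]=CC(=O)/C=C/c1cc(ccc1OCc1ccccc1)[C@@H]1CCC2(OCCO2)c2c(OC(=O)C(C)(C)C)ccc(OC(=O)C(C)(C)C)c12
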